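The plan makes ring B itself, rather than its two aryl ether bonds, the late disconnection. Ring B has oxygen on B1 (to ring A) and on B4 in a para relation. It also has oxygen on B2 and B6 (to ring C) and hydrogen on B3 and B5, which is the 4-alkoxyphenol signature of a Dötz benzannulation. One operation joins a methoxy(2-methoxyvinyl)carbene chromium complex, one of its CO ligands and the ethynyl ether of the permethylated ring C–D–E terphenyl phenol, forming B4–B5, B6–B1 and B1–B2. The congested B6–O–C1 linkage is therefore installed earlier, on a linear two-carbon unit. B1–OH emerges as the sole unprotected hydroxyl, which is where ring A goes.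

Key step: step 8

**Labels.** Ring A is 3,5-dihydroxyphenoxy. Ring B is B1 (O to ring A), B2 (OH), B3 (H), B4 (OH), B5 (H), B6 (O to ring C). Ring C is C1 (O to ring B), C2, C4 and C6 (OH), C3 (ring D), C5 (ring E). Rings D and E are 2,4,6-trihydroxyphenyl. The target has no stereocentre, and the C3–D and C5–E axes are not stereogenic because rings D and E are symmetric about them.

**Remark on the chemistry (assumption).**
- All thirteen hydroxyl groups travel as methyl ethers.
- The formyl group of the starting aldehyde is kept as the masked C1 hydroxyl until both biaryl bonds are made, so no phenol protecting group is needed.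
- That ring has no free ortho or para hydroxyl, so the aldehyde-to-phenol change is run as a peracid Baeyer–Villiger oxidation.
- In the SMILES each CO ligand is written as =C=O on chromium and an η6 arene–chromium bond as a dot.

## Route

Step 1
Reactants: 1 2,4,6-trimethoxybenzaldehyde
Product: 2 3,5-dibromo-2,4,6-trimethoxybenzaldehyde
Conditions: NBS (2.2 equiv), MeCN, 0 °C → rt
Reagents that add atoms: N-bromosuccinimide, O=C1CCC(=O)N1Br
Why: Electrophilic aromatic bromination should fill C3 and C5, the only free ring positions, because each is ortho or para to all three methoxy groups and meta to the formyl group, and the lack of a para-dioxygen pattern protects the ring from oxidation to a quinone.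

Step 2
Reactants: 2 3,5-dibromo-2,4,6-trimethoxybenzaldehyde; 3 1,3,5-trimethoxybenzene
Product: 6 2,4,6-trimethoxy-3,5-bis(2,4,6-trimethoxyphenyl)benzaldehyde, via 2,4,6-trimethoxyphenyllithium 4 (not isolated), via chloro(2,4,6-trimethoxyphenyl)zinc 5 (not isolated)
Conditions: 3 (3 equiv), n-BuLi, THF, 0 °C → rt; ZnCl2, THF; then 2, Pd2(dba)3 (cat.), RuPhos (cat.), THF/NMP, 70 °C
Reagents that add atoms: none
Why: In this double Negishi coupling, lithiation of 3 between two methoxy groups and transmetallation give an arylzinc that neither protodemetallates nor adds to the hindered aldehyde, a bulky electron-rich biarylphosphine on zerovalent palladium is an established answer to tetra-ortho-substituted biaryls, and the formyl group activates both C–Br bonds for oxidative addition.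

Step 3
Reactants: 6 2,4,6-trimethoxy-3,5-bis(2,4,6-trimethoxyphenyl)benzaldehyde
Product: 8 2,4,6-trimethoxy-3,5-bis(2,4,6-trimethoxyphenyl)phenol, via terphenyl formate 7 (not isolated)
Conditions: mCPBA, CH2Cl2, 0 °C → rt; aq. Na2S2O3/NaHCO3 wash; then K2CO3 (cat.), MeOH, Ar, rt
Reagents that add atoms: 3-chloroperoxybenzoic acid (mCPBA), O=C(OO)c1cccc(Cl)c1
Why: In this Baeyer–Villiger oxidation the alkoxy-rich, doubly ortho-substituted aryl group should migrate in preference to hydrogen, the formate shields the oxidation-prone phenol until the peracid is washed out, and carbonate-catalysed transesterification then frees C1–OH.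

Step 4
Reactants: 8 2,4,6-trimethoxy-3,5-bis(2,4,6-trimethoxyphenyl)phenol; 9 trichloroethylene
Product: 11 (E)-1,2-dichlorovinyl 2,4,6-trimethoxy-3,5-bis(2,4,6-trimethoxyphenyl)phenyl ether, via dichloroacetylene 10 (not isolated)
Conditions: KH, THF, 0 °C; 9, −50 °C → rt
Reagents that add atoms: none
Why: Base turns 9 into dichloroacetylene in solution and the potassium phenoxide adds to it in an anti sense (nucleophilic addition to a haloalkyne, the standard entry to 1,2-dichlorovinyl ethers), so the C1–O bond forms on a linear unhindered carbon that does not feel the two ortho methoxy groups.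

Step 5
Reactants: 11 (E)-1,2-dichlorovinyl 2,4,6-trimethoxy-3,5-bis(2,4,6-trimethoxyphenyl)phenyl ether
Product: 14 ethynyl 2,4,6-trimethoxy-3,5-bis(2,4,6-trimethoxyphenyl)phenyl ether, via chloroethynyl ether 12 (not isolated), via lithium aryloxyacetylide 13 (not isolated)
Conditions: n-BuLi (3 equiv), THF, −78 → −40 °C; H2O, −78 °C; filtration through basic alumina, used at once
Reagents that add atoms: none
Why: Elimination of HCl, chlorine–lithium exchange on the chloroalkyne and protonation make up the usual dichlorovinyl ether route to aryl ynol ethers, the aryl group offers no β-hydrogen for retro-ene loss, and any lithiation of rings D or E between two methoxy groups is undone by the same quench.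

Step 6
Reactants: 15 chromium hexacarbonyl Cr(CO)6; 16 ethynyltrimethylsilane
Product: 19 pentacarbonyl[1-methoxy-3-(trimethylsilyl)prop-2-yn-1-ylidene]chromium, via lithium (trimethylsilyl)acetylide 17 (not isolated), via lithium acylchromate 18 (not isolated)
Conditions: 16, n-BuLi, THF, −78 °C; Cr(CO)6, −78 °C → rt; MeOTf, CH2Cl2, 0 °C
Reagents that add atoms: methyl trifluoromethanesulfonate, COS(=O)(=O)C(F)(F)F
Why: In this Fischer carbene synthesis the acetylide adds to a CO ligand of Cr(CO)6 and the acylchromate oxygen is methylated by a hard electrophile, a well-used preparation of silylalkynyl(methoxy)carbene complexes.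

Step 7
Reactants: 19 pentacarbonyl[1-methoxy-3-(trimethylsilyl)prop-2-yn-1-ylidene]chromium
Product: 21 pentacarbonyl[(E)-1,3-dimethoxyprop-2-en-1-ylidene]chromium, via ethynylcarbene complex 20 (not isolated)
Conditions: NaOMe (cat.), MeOH/THF, −40 → 0 °C
Reagents that add atoms: methanol, CO
Why: Methoxide cleaves the acceptor-activated alkynyl C–Si bond and methanol then adds to the β-carbon (base-catalysed Michael addition of alcohols to alkynylcarbene complexes), competing attack at the carbene carbon only exchanges OMe for OMe, and the push–pull double bond should settle in the E form.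

Step 8
Reactants: 14 ethynyl 2,4,6-trimethoxy-3,5-bis(2,4,6-trimethoxyphenyl)phenyl ether; 21 pentacarbonyl[(E)-1,3-dimethoxyprop-2-en-1-ylidene]chromium
Product: 23 2,4-dimethoxy-6-[2,4,6-trimethoxy-3,5-bis(2,4,6-trimethoxyphenyl)phenoxy]phenol (rings B to E with B1–OH free), via tricarbonylchromium complex 22 (not isolated)
Conditions: 21 (1.5 equiv), degassed THF (0.3 M), Ar, 50 °C; then air, Et2O, daylight, rt
Reagents that add atoms: none
Why: Thermal loss of one CO from 21 lets the alkyne of 14 bind and insert so that the carbene carbon (B4) bonds to the terminal CH (B5) and chromium moves to the aryloxy-bearing carbon (B6), after which migration of a CO ligand onto B6 gives a dienylketene whose carbonyl carbon is B1. Ring B closes by 6π electrocyclisation of this ketene onto the methoxy-bearing vinyl terminus (B1–B2), and enolisation gives the 4-methoxyphenol as its Cr(CO)3 complex 22, which air and light strip to 23. This is the Dötz [3+2+1] benzannulation of an alkenyl(methoxy)carbene complex of zerovalent chromium with a terminal alkyne, a reaction in which aryl ethynyl ethers are established partners for making diaryl ethers. No stereocentre is formed, and the double-bond geometry of 21 is erased on aromatisation. The step needs the regiochemistry that places OAr next to the CO-derived carbon, and both the size difference between H and OAr and the polarisation of the ynol ether (nucleophilic CH toward the electrophilic carbene carbon) point that way. It also needs CO insertion to outrun five-membered-ring closure, which chromium, an alkoxy rather than amino carbene, an alkenyl rather than aryl complex and a concentrated solution all favour.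

Step 9
Reactants: 23 2,4-dimethoxy-6-[2,4,6-trimethoxy-3,5-bis(2,4,6-trimethoxyphenyl)phenoxy]phenol; 24 1-iodo-3,5-dimethoxybenzene
Product: 25 1-(3,5-dimethoxyphenoxy)-2,4-dimethoxy-6-[2,4,6-trimethoxy-3,5-bis(2,4,6-trimethoxyphenyl)phenoxy]benzene (tridecamethyl ether of the target)
Conditions: 24, CuI (cat.), picolinic acid (cat.), K3PO4, DMSO, Ar, 90 °C
Reagents that add atoms: none
Why: For this Ullmann-type C–O coupling the CuI/picolinic acid system is established for 2,6-disubstituted phenols, iodide 24 has no ortho substituent, and exclusion of air protects the easily oxidised 4-methoxyphenol.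

Step 10
Reactants: 25 tridecamethyl ether of the target
Product: 26 4-(3,5-dihydroxyphenoxy)-5-[2,4,6-trihydroxy-3,5-bis(2,4,6-trihydroxyphenyl)phenoxy]benzene-1,3-diol (CNP0228669.0)
Conditions: BBr3 (about 3 equiv per OMe), CH2Cl2, −78 °C → rt; ice-water; EtOAc extraction and Sephadex LH-20 under Ar
Reagents that add atoms: none
Why: In this global Lewis-acid ether cleavage BBr3 binds each methoxy oxygen and bromide removes the methyl group by SN2, the diaryl ether and biaryl bonds are inert, and staying at or below room temperature should avoid dibenzofuran closure between ortho hydroxyls of ring C and rings D or E.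

## Compound list

1 | 2,4,6-trimethoxybenzaldehyde | COc1cc(OC)c(C=O)c(OC)c1 | starting material
2 | 3,5-dibromo-2,4,6-trimethoxybenzaldehyde | O=Cc1c(OC)c(Br)c(OC)c(Br)c1OC | intermediate
3 | 1,3,5-trimethoxybenzene | COc1cc(OC)cc(OC)c1 | starting material
4 | 2,4,6-trimethoxyphenyllithium | [Li]c1c(OC)cc(OC)cc1OC | intermediate
5 | chloro(2,4,6-trimethoxyphenyl)zinc | Cl[Zn]c1c(OC)cc(OC)cc1OC | intermediate
6 | 2,4,6-trimethoxy-3,5-bis(2,4,6-trimethoxyphenyl)benzaldehyde | O=Cc1c(OC)c(-c2c(OC)cc(OC)cc2OC)c(OC)c(-c2c(OC)cc(OC)cc2OC)c1OC | intermediate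
7 | 2,4,6-trimethoxy-3,5-bis(2,4,6-trimethoxyphenyl)phenyl formate | O=COc1c(OC)c(-c2c(OC)cc(OC)cc2OC)c(OC)c(-c2c(OC)cc(OC)cc2OC)c1OC | intermediate
8 | 2,4,6-trimethoxy-3,5-bis(2,4,6-trimethoxyphenyl)phenol | Oc1c(OC)c(-c2c(OC)cc(OC)cc2OC)c(OC)c(-c2c(OC)cc(OC)cc2OC)c1OC | intermediate
9 | trichloroethylene | ClC=C(Cl)Cl | starting material
10 | dichloroacetylene | ClC#CCl | intermediate
11 | (E)-1,2-dichlorovinyl 2,4,6-trimethoxy-3,5-bis(2,4,6-trimethoxyphenyl)phenyl ether | Cl/C=C(/Cl)Oc1c(OC)c(-c2c(OC)cc(OC)cc2OC)c(OC)c(-c2c(OC)cc(OC)cc2OC)c1OC | intermediate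
12 | chloroethynyl 2,4,6-trimethoxy-3,5-bis(2,4,6-trimethoxyphenyl)phenyl ether | ClC#COc1c(OC)c(-c2c(OC)cc(OC)cc2OC)c(OC)c(-c2c(OC)cc(OC)cc2OC)c1OC | intermediate
13 | lithium 2-[2,4,6-trimethoxy-3,5-bis(2,4,6-trimethoxyphenyl)phenoxy]ethynide | [Li]C#COc1c(OC)c(-c2c(OC)cc(OC)cc2OC)c(OC)c(-c2c(OC)cc(OC)cc2OC)c1OC | intermediate
14 | ethynyl 2,4,6-trimethoxy-3,5-bis(2,4,6-trimethoxyphenyl)phenyl ether | C#COc1c(OC)c(-c2c(OC)cc(OC)cc2OC)c(OC)c(-c2c(OC)cc(OC)cc2OC)c1OC | intermediate
15 | chromium hexacarbonyl Cr(CO)6 | O=C=[Cr](=C=O)(=C=O)(=C=O)(=C=O)=C=O | starting material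
16 | ethynyltrimethylsilane | C#C[Si](C)(C)C | starting material
17 | lithium (trimethylsilyl)acetylide | [Li]C#C[Si](C)(C)C | intermediate
18 | lithium pentacarbonyl[1-oxido-3-(trimethylsilyl)prop-2-yn-1-ylidene]chromate | [Li]OC(C#C[Si](C)(C)C)=[Cr](=C=O)(=C=O)(=C=O)(=C=O)=C=O | intermediate
19 | pentacarbonyl[1-methoxy-3-(trimethylsilyl)prop-2-yn-1-ylidene]chromium | COC(C#C[Si](C)(C)C)=[Cr](=C=O)(=C=O)(=C=O)(=C=O)=C=O | intermediate
20 | pentacarbonyl(1-methoxyprop-2-yn-1-ylidene)chromium | COC(C#C)=[Cr](=C=O)(=C=O)(=C=O)(=C=O)=C=O | intermediate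
21 | pentacarbonyl[(E)-1,3-dimethoxyprop-2-en-1-ylidene]chromium | CO/C=C/C(OC)=[Cr](=C=O)(=C=O)(=C=O)(=C=O)=C=O | intermediate
22 | tricarbonylchromium complex of 23, η6-bound through ring B | COc1cc(OC)c(O)c(Oc2c(OC)c(-c3c(OC)cc(OC)cc3OC)c(OC)c(-c3c(OC)cc(OC)cc3OC)c2OC)c1.O=C=[Cr](=C=O)=C=O | intermediate
23 | 2,4-dimethoxy-6-[2,4,6-trimethoxy-3,5-bis(2,4,6-trimethoxyphenyl)phenoxy]phenol | Oc1c(OC)cc(OC)cc1Oc1c(OC)c(-c2c(OC)cc(OC)cc2OC)c(OC)c(-c2c(OC)cc(OC)cc2OC)c1OC | intermediate
24 | 1-iodo-3,5-dimethoxybenzene | COc1cc(I)cc(OC)c1 | starting material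
25 | 1-(3,5-dimethoxyphenoxy)-2,4-dimethoxy-6-[2,4,6-trimethoxy-3,5-bis(2,4,6-trimethoxyphenyl)phenoxy]benzene | COc1cc(OC)cc(Oc2c(OC)cc(OC)cc2Oc2c(OC)c(-c3c(OC)cc(OC)cc3OC)c(OC)c(-c3c(OC)cc(OC)cc3OC)c2OC)c1 | intermediate
26 | 4-(3,5-dihydroxyphenoxy)-5-[2,4,6-trihydroxy-3,5-bis(2,4,6-trihydroxyphenyl)phenoxy]benzene-1,3-diol (CNP0228669.0) | Oc1cc(O)cc(Oc2c(O)cc(O)cc2Oc2c(O)c(-c3c(O)cc(O)cc3O)c(O)c(-c3c(O)cc(O)cc3O)c2O)c1 | target

## Step count and risks

Total step count: 10. Longest linear sequence: 8 steps (steps 1 to 5, then 8 to 10). The carbene branch (steps 6 and 7) joins at step 8.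

**1. Step 8.**
- What may go wrong: the β-methoxy donor makes the metal centre electron-rich, so CO insertion may lose out to direct five-membered-ring closure of the vinylcarbene intermediate. The ynol ether may also oligomerise or hydrate before it inserts.
- Fallback (sets out from 8, comes back at 23): ring B is taken from an existing arene and the B6–O–C1 bond is made by copper catalysis. Commercial 5-iodovanillin (4-hydroxy-3-iodo-5-methoxybenzaldehyde) is benzylated (BnBr, K2CO3, DMF) to 4-(benzyloxy)-3-iodo-5-methoxybenzaldehyde F1. Baeyer–Villiger oxidation (mCPBA, CH2Cl2) gives 4-(benzyloxy)-3-iodo-5-methoxyphenyl formate F2, and methanolysis (K2CO3 cat., MeOH) gives 4-(benzyloxy)-3-iodo-5-methoxyphenol F3. Methylation (MeI, K2CO3, acetone) gives 2-(benzyloxy)-1-iodo-3,5-dimethoxybenzene F4. Ullmann coupling of 8 with F4 (CuI, picolinic acid, K3PO4, DMSO, 100 °C, Ar) gives the B1-O-benzyl ether of 23 F5. Hydrogenolysis (H2, Pd/C, EtOAc/MeOH) then returns to 23.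

**2. Step 2.**
- What may go wrong: the second oxidative addition occurs at a C–Br bond flanked by two methoxy groups and buttressed by the first new aryl ring. It may be slow enough for hydrodebromination and arylzinc homocoupling to take over.
- Fallback (sets out from 1 and 3, comes back at 6): a stoichiometric copper-mediated mixed Ullmann biaryl coupling replaces palladium catalysis. Compound 1 is diiodinated (N-iodosuccinimide, CF3CO2H cat., MeCN) to 3,5-diiodo-2,4,6-trimethoxybenzaldehyde F6. Aryllithium 4, made from 3 as before, is transmetallated with CuBr·SMe2 to (2,4,6-trimethoxyphenyl)copper F7. Heating F7 with F6 in pyridine gives 6.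

**3. Step 9.**
- What may go wrong: C–O bond formation at the doubly ortho-flanked B1 oxygen may be sluggish, so that oxidation of the electron-rich phenoxide at the copper centre competes.
- Fallback (sets out from 23, comes back at 25): metal-free O-arylation with an aryne, which is far less sensitive to crowding. Commercial 3,5-dimethoxyphenol is brominated ortho to the hydroxyl (NBS, CH2Cl2, −78 °C) to 2-bromo-3,5-dimethoxyphenol F8 and silylated (HMDS, THF, reflux) to (2-bromo-3,5-dimethoxyphenoxy)trimethylsilane F9. Bromine–lithium exchange (n-BuLi, −78 °C), retro-Brook O-to-C silyl shift and trapping with Tf2O convert F9 into 3,5-dimethoxy-2-(trimethylsilyl)phenyl trifluoromethanesulfonate F10. CsF in MeCN at rt releases 3,5-dimethoxybenzyne F11 in the presence of 23. The phenoxide should add to the aryne carbon remote from the flanking methoxy group, and this position gives the 3,5-dimethoxyphenyl ether 25.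

Further compounds
F1 | step 8 | 4-(benzyloxy)-3-iodo-5-methoxybenzaldehyde | O=Cc1cc(I)c(OCc2ccccc2)c(OC)c1
F2 | step 8 | 4-(benzyloxy)-3-iodo-5-methoxyphenyl formate | O=COc1cc(I)c(OCc2ccccc2)c(OC)c1
F3 | step 8 | 4-(benzyloxy)-3-iodo-5-methoxyphenol | Oc1cc(I)c(OCc2ccccc2)c(OC)c1
F4 | step 8 | 2-(benzyloxy)-1-iodo-3,5-dimethoxybenzene | COc1cc(I)c(OCc2ccccc2)c(OC)c1
F5 | step 8 | 2-(benzyloxy)-1,5-dimethoxy-3-[2,4,6-trimethoxy-3,5-bis(2,4,6-trimethoxyphenyl)phenoxy]benzene (B1-O-benzyl ether of 23) | COc1cc(Oc2c(OC)c(-c3c(OC)cc(OC)cc3OC)c(OC)c(-c3c(OC)cc(OC)cc3OC)c2OC)c(OCc2ccccc2)c(OC)c1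
F6 | step 2 | 3,5-diiodo-2,4,6-trimethoxybenzaldehyde | O=Cc1c(OC)c(I)c(OC)c(I)c1OC
F7 | step 2 | (2,4,6-trimethoxyphenyl)copper | [Cu]c1c(OC)cc(OC)cc1OC
F8 | step 9 | 2-bromo-3,5-dimethoxyphenol | COc1cc(O)c(Br)c(OC)c1
F9 | step 9 | (2-bromo-3,5-dimethoxyphenoxy)trimethylsilane | COc1cc(O[Si](C)(C)C)c(Br)c(OC)c1
F10 | step 9 | 3,5-dimethoxy-2-(trimethylsilyl)phenyl trifluoromethanesulfonate | COc1cc(OS(=O)(=O)C(F)(F)F)c([Si](C)(C)C)c(OC)c1
F11 | step 9 | 3,5-dimethoxybenzyne (1,2-didehydro-3,5-dimethoxybenzene) | COC1=CC(OC)=CC#C1
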